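**Assumptions:** the two building blocks of step 1 are bought as catalogue chemicals. In step 4 the catalyst antipode that delivers the 1R series is used; the choice must be confirmed in the first run. Atom labels C-1 to C-8a refer to the dihydronaphthalene numbering of the target.

## Retrosynthetic overview

1. Target ⇐ removal of two benzyl ethers and one tert-butyl ester from a fully protected (1R,2S)-dihydronaphthalene.
2. Key disconnection (one operation, two rings): open ring B at C-1–C-8a and the pyranone at its lactone C–O bond ⇒ one acyclic aryl triene acid carrying a 2-oxo-ester arm.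
3. The 2-oxo-ester arm ⇐ vinylogous Claisen of a C-methyl group with di-tert-butyl oxalate; the triene half-acid ⇐ Stobbe condensation, which places the free acid on C-2 and the methyl ester on C-3.
4. The alkylidene succinate partner ⇐ Horner–Wadsworth–Emmons olefination of a C5 ene-al ester with a phosphonosuccinate.
5. Ring order: ring A is bought (a benzaldehyde); the pyranone and ring B are then closed together in the key step, where a chiral acid sets C-1 and C-2 follows as trans.

## Route

Step 1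
Reactants: 1 methyl (E)-3-methyl-4-oxobut-2-enoate; 2 dimethyl 2-(dimethoxyphosphoryl)butanedioate
Product: 3 dimethyl (2E)-2-[(2E)-4-methoxy-2-methyl-4-oxobut-2-en-1-ylidene]butanedioate
Conditions: NaH (1.05 equiv), THF, 0 °C; then 1, −20 °C → rt
Reagents that add atoms: none
Why: Horner–Wadsworth–Emmons olefination; the stabilised phosphonate anion adds 1,2 to the aldehyde and syn-elimination gives the (E)-alkylidene succinate (aldehyde residue trans to the ester on the same carbon), with no stereocentre formed.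

Step 2
Reactants: 3 dimethyl (2E)-2-[(2E)-4-methoxy-2-methyl-4-oxobut-2-en-1-ylidene]butanedioate; 4 3,4-bis(benzyloxy)benzaldehyde
Product: 6 (2E,3E)-3-[3,4-bis(benzyloxy)benzylidene]-4-methoxy-2-[(2E)-4-methoxy-2-methyl-4-oxobut-2-en-1-ylidene]-4-oxobutanoic acid, via Stobbe lactone 5 (not isolated)
Conditions: LiN(iPr)2 (1.1 equiv), THF, −78 °C; then 4, −78 °C → rt; aq. HCl work-up
Reagents that add atoms: none
Why: Stobbe condensation; the extended enolate formed at the CH2 of 3 adds to 4, the alkoxide lactonises onto the ester of the neighbouring alkylidene carbon (lactone 5), and E1cB ring opening gives the (E)-benzylidene with the free acid on the future C-2 and the methyl ester on the future C-3, leaving no stereocentre.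

Step 3
Reactants: 6 (2E,3E)-3-[3,4-bis(benzyloxy)benzylidene]-4-methoxy-2-[(2E)-4-methoxy-2-methyl-4-oxobut-2-en-1-ylidene]-4-oxobutanoic acid; 7 di-tert-butyl oxalate
Product: 8 (2E,3E)-3-[3,4-bis(benzyloxy)benzylidene]-2-[(2E)-5-tert-butoxy-2-(2-methoxy-2-oxoethylidene)-4,5-dioxopentylidene]-4-methoxy-4-oxobutanoic acid
Conditions: KOtBu (3.3 equiv), THF, −20 °C → rt; cold 1 M HCl to pH 3
Reagents that add atoms: none
Why: Vinylogous Claisen condensation (the classical oxalate/β-methyl-enoate reaction); the carboxylate is inert, the C-methyl group is the only enolisable position, γ-acylation is driven by the stabilised enolate of the 2-oxo ester, and tBuO− matches the oxalate so nothing transesterifies; no stereocentre is formed.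

Step 4
Reactants: 8 (2E,3E)-3-[3,4-bis(benzyloxy)benzylidene]-2-[(2E)-5-tert-butoxy-2-(2-methoxy-2-oxoethylidene)-4,5-dioxopentylidene]-4-methoxy-4-oxobutanoic acid
Product: 10 (1R,2S)-6,7-bis(benzyloxy)-1-[6-(tert-butoxycarbonyl)-2-oxo-2H-pyran-4-yl]-3-(methoxycarbonyl)-1,2-dihydronaphthalene-2-carboxylic acid, via pyranone triene acid 9 (not isolated)
Conditions: chiral IDPi Brønsted acid (N,N'-bis(triflyl) imidodiphosphorimidate from two 3,3'-bis[3,5-bis(trifluoromethyl)phenyl]-BINOL units, 10 mol %, the enantiomer that gives 1R), 5 Å molecular sieves, toluene, 25 → 45 °C, under argon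
Reagents that add atoms: none
Why: Proposed new method: the confined strong acid first catalyses enol lactonisation of the 2-hydroxy-dienoate (loss of MeOH gives pyranone 9), then protonates the C-2 carboxyl so that the arene carbon para to a benzyloxy group attacks C-1 in a six-ring conjugate Friedel–Crafts closure (formally 6π-electrocyclisation/1,5-H shift) inside a chiral ion pair, which sets C-1 as R, and protonation of the dienol syn to the pyranone (the thermodynamic trans isomer) sets C-2 as S; the closest known reaction types are the triflic-acid cyclisation of (E,E)-dibenzylidenesuccinates to trans-1-aryl-1,2-dihydronaphthalenes, the acid closure of oxalocrotonates to 2-pyrone-6-carboxylates, and chiral Brønsted-acid-catalysed Nazarov and Friedel–Crafts cyclisations.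

Step 5
Reactants: 10 (1R,2S)-6,7-bis(benzyloxy)-1-[6-(tert-butoxycarbonyl)-2-oxo-2H-pyran-4-yl]-3-(methoxycarbonyl)-1,2-dihydronaphthalene-2-carboxylic acid
Product: 11 (1R,2S)-1-(6-carboxy-2-oxo-2H-pyran-4-yl)-6,7-dihydroxy-3-(methoxycarbonyl)-1,2-dihydronaphthalene-2-carboxylic acid
Conditions: BCl3 (6 equiv), pentamethylbenzene (6 equiv), CH2Cl2, −78 → −20 °C; THF/H2O quench
Reagents that add atoms: none
Why: Lewis-acid dealkylation with a cation scavenger cleaves both aryl benzyl ethers and the tert-butyl ester at low temperature, while the methyl ester, the pyranone and the conjugated alkene are untouched and the acidic, non-basic medium leaves C-1 and C-2 unchanged.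

## Compound list

1 | methyl (E)-3-methyl-4-oxobut-2-enoate | COC(=O)/C=C(\C)C=O | starting material
2 | dimethyl 2-(dimethoxyphosphoryl)butanedioate | COC(=O)CC(C(=O)OC)P(=O)(OC)OC | starting material
3 | dimethyl (2E)-2-[(2E)-4-methoxy-2-methyl-4-oxobut-2-en-1-ylidene]butanedioate | COC(=O)/C=C(\C)/C=C(\CC(=O)OC)C(=O)OC | intermediate
4 | 3,4-bis(benzyloxy)benzaldehyde | O=Cc1ccc(OCc2ccccc2)c(OCc2ccccc2)c1 | starting material
5 | methyl 2-[3,4-bis(benzyloxy)phenyl]-4-[(2E)-4-methoxy-2-methyl-4-oxobut-2-en-1-ylidene]-5-oxooxolane-3-carboxylate (Stobbe lactone; E-alkylidene, ring stereocentres undefined) | COC(=O)/C=C(\C)/C=C1/C(=O)OC(c2ccc(OCc3ccccc3)c(OCc3ccccc3)c2)C1C(=O)OC | intermediate (not isolated)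
6 | (2E,3E)-3-[3,4-bis(benzyloxy)benzylidene]-4-methoxy-2-[(2E)-4-methoxy-2-methyl-4-oxobut-2-en-1-ylidene]-4-oxobutanoic acid | COC(=O)/C=C(\C)/C=C(C(=O)O)\C(C(=O)OC)=C/c1ccc(OCc2ccccc2)c(OCc2ccccc2)c1 | intermediate
7 | di-tert-butyl oxalate | CC(C)(C)OC(=O)C(=O)OC(C)(C)C | starting material
8 | (2E,3E)-3-[3,4-bis(benzyloxy)benzylidene]-2-[(2E)-5-tert-butoxy-2-(2-methoxy-2-oxoethylidene)-4,5-dioxopentylidene]-4-methoxy-4-oxobutanoic acid (drawn as the 2-oxo ester, largely enolised; the ethylidene ester is cis to the CH2–CO–CO2tBu arm) | COC(=O)/C=C(\CC(=O)C(=O)OC(C)(C)C)/C=C(C(=O)O)\C(C(=O)OC)=C/c1ccc(OCc2ccccc2)c(OCc2ccccc2)c1 | intermediate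
9 | (2E,3E)-3-[3,4-bis(benzyloxy)benzylidene]-2-{[6-(tert-butoxycarbonyl)-2-oxo-2H-pyran-4-yl]methylidene}-4-methoxy-4-oxobutanoic acid | CC(C)(C)OC(=O)c1cc(/C=C(C(=O)O)\C(C(=O)OC)=C/c2ccc(OCc3ccccc3)c(OCc3ccccc3)c2)cc(=O)o1 | intermediate (not isolated)
10 | (1R,2S)-6,7-bis(benzyloxy)-1-[6-(tert-butoxycarbonyl)-2-oxo-2H-pyran-4-yl]-3-(methoxycarbonyl)-1,2-dihydronaphthalene-2-carboxylic acid | COC(=O)C1=Cc2cc(OCc3ccccc3)c(OCc3ccccc3)cc2[C@@H](c2cc(C(=O)OC(C)(C)C)oc(=O)c2)[C@@H]1C(=O)O | intermediate
11 | (1R,2S)-1-(6-carboxy-2-oxo-2H-pyran-4-yl)-6,7-dihydroxy-3-(methoxycarbonyl)-1,2-dihydronaphthalene-2-carboxylic acid (CNP0333269.1) | COC(=O)C1=Cc2cc(O)c(O)cc2[C@@H](c2cc(C(=O)O)oc(=O)c2)[C@@H]1C(=O)O | target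

## Step count

Total steps: 5. Longest linear sequence: 5 (1 → 3 → 6 → 8 → 10 → 11).

## Steps most likely to fail, and fallbacks

**Step 4 is the most likely to fail.** A catalytic chiral acid may be too weak for the Friedel–Crafts closure or may give poor enantiocontrol. The fallback gives up catalyst control: it sets out from 8 and comes back at 10. An achiral strong acid (5 mol % bis(trifluoromethanesulfonyl)imide in toluene at rt) is used, or failing that TsOH-catalysed lactonisation at 80 °C followed by thermal 6π-electrocyclisation/[1,5]-H shift in o-xylene at 140 °C. Either closes both rings and gives the racemic trans acid F1. Preparative chiral SFC on an amylose carbamate phase then delivers 10 and leaves its (1S,2R) enantiomer F2 as the discarded half.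

**Step 3 is next.** Claisen acylation of the trianionic triene 6 may give α-acylation, isomerisation or no reaction. The fallback builds the pyranone before any fragment union and avoids strong base afterwards: it sets out from 1 and comes back at 9, which closes to 10 under the step 4 conditions.
- Acetalisation of 1 (HC(OMe)3, TsOH, MeOH) gives methyl (E)-4,4-dimethoxy-3-methylbut-2-enoate F3.
- Oxalylation of F3 with 7 and KOtBu, then aqueous HCl in THF (lactonisation and acetal hydrolysis), gives tert-butyl 4-formyl-2-oxo-2H-pyran-6-carboxylate F4.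
- Mild olefination of F4 with 2 (LiCl, iPr2NEt, MeCN) gives the pyranonyl alkylidene succinate F5.
- Soft-enolisation aldol of F5 with 4 (TiCl4, Et3N, CH2Cl2, −78 °C → rt), whose titanium aldolate lactonises on warming, gives the paraconic lactone F6.
- The acid of step 4 opens F6 by ionisation of the p-benzyloxybenzylic C–O bond and loss of the C-3 proton, giving 9.

**Step 2 is third.** The extended enolate of 3 may react at the wrong carbon, or lactone 5 may not open cleanly. The fallback reverses the order of the two olefinations and differentiates the carboxyls with a tert-butyl ester: it sets out from 4 (1 enters later) and comes back at 6.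
- Stobbe condensation of 4 with dimethyl succinate (NaOMe, MeOH, reflux) gives the half-ester F7, already carrying the C-3 methyl ester.
- Esterification (Boc2O, DMAP, tBuOH) gives the mixed diester F8.
- Its lithium enolate (LiN(iPr)2, THF, −78 °C) adds to 1 and a cold quench gives the aldol adduct F9.
- Dehydration (MsCl, Et3N, then DBU) gives the diene tert-butyl ester F10.
- TFA in CH2Cl2 frees the C-2 acid and gives 6.

## Further compounds

F1 | step 4 | racemic trans acid (1:1 mixture of 10 and its enantiomer) | COC(=O)C1=Cc2cc(OCc3ccccc3)c(OCc3ccccc3)cc2[C@@H](c2cc(C(=O)OC(C)(C)C)oc(=O)c2)[C@@H]1C(=O)O.COC(=O)C1=Cc2cc(OCc3ccccc3)c(OCc3ccccc3)cc2[C@H](c2cc(C(=O)OC(C)(C)C)oc(=O)c2)[C@H]1C(=O)O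
F2 | step 4 | (1S,2R)-6,7-bis(benzyloxy)-1-[6-(tert-butoxycarbonyl)-2-oxo-2H-pyran-4-yl]-3-(methoxycarbonyl)-1,2-dihydronaphthalene-2-carboxylic acid | COC(=O)C1=Cc2cc(OCc3ccccc3)c(OCc3ccccc3)cc2[C@H](c2cc(C(=O)OC(C)(C)C)oc(=O)c2)[C@H]1C(=O)O
F3 | step 3 | methyl (E)-4,4-dimethoxy-3-methylbut-2-enoate | COC(=O)/C=C(\C)C(OC)OC
F4 | step 3 | tert-butyl 4-formyl-2-oxo-2H-pyran-6-carboxylate | CC(C)(C)OC(=O)c1cc(C=O)cc(=O)o1
F5 | step 3 | dimethyl (E)-2-{[6-(tert-butoxycarbonyl)-2-oxo-2H-pyran-4-yl]methylidene}butanedioate | COC(=O)C/C(C(=O)OC)=C\c1cc(C(=O)OC(C)(C)C)oc(=O)c1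
F6 | step 3 | methyl 2-[3,4-bis(benzyloxy)phenyl]-4-{[6-(tert-butoxycarbonyl)-2-oxo-2H-pyran-4-yl]methylidene}-5-oxooxolane-3-carboxylate (ring stereocentres undefined) | O=C1OC(c2ccc(OCc3ccccc3)c(OCc3ccccc3)c2)C(C(=O)OC)/C1=C\c4cc(C(=O)OC(C)(C)C)oc(=O)c4
F7 | step 2 | (E)-4-[3,4-bis(benzyloxy)phenyl]-3-(methoxycarbonyl)but-3-enoic acid | OC(=O)C/C(C(=O)OC)=C\c1ccc(OCc2ccccc2)c(OCc2ccccc2)c1
F8 | step 2 | 4-tert-butyl 1-methyl (2E)-2-[3,4-bis(benzyloxy)benzylidene]butanedioate | CC(C)(C)OC(=O)C/C(C(=O)OC)=C\c1ccc(OCc2ccccc2)c(OCc2ccccc2)c1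
F9 | step 2 | 4-tert-butyl 1-methyl (2E)-2-[3,4-bis(benzyloxy)benzylidene]-3-[(2E)-1-hydroxy-4-methoxy-2-methyl-4-oxobut-2-en-1-yl]butanedioate (two sp3 centres undefined) | COC(=O)/C=C(\C)C(O)C(C(=O)OC(C)(C)C)/C(C(=O)OC)=C\c1ccc(OCc2ccccc2)c(OCc2ccccc2)c1
F10 | step 2 | 1-tert-butyl 4-methyl (2E,3E)-3-[3,4-bis(benzyloxy)benzylidene]-2-[(2E)-4-methoxy-2-methyl-4-oxobut-2-en-1-ylidene]butanedioate | COC(=O)/C=C(\C)/C=C(C(=O)OC(C)(C)C)\C(C(=O)OC)=C/c1ccc(OCc2ccccc2)c(OCc2ccccc2)c1
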